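In the closed, stirred vessel the starting complex meets a fixed 0.100 M of incoming ligand, and the species to watch is the complex with two exchanged, as a percentage y of the starting complex charged.

| setting | beta | theta | eta | north | north-east | east | south |
|---|---|---|---|---|---|---|---|
| starting complex | 0.035 M | 0.14 M | 0.41 M | 0.050 M | 0.10 M | 0.20 M | 0.40 M |
| incoming ligand | 0.10 M | 0.10 M | 0.10 M | 0.100 M | 0.100 M | 0.100 M | 0.100 M |
| remark | run made earlier | run made earlier | run made earlier |  |  |  |  |
| time |  |  |  | 6.0 h | 6.0 h | 6.0 h | 6.0 h |

- beta (time / h: complex with two exchanged / %): 0.833: 1.0; 1.50: 2.1; 2.50: 2.6; 3.00: 4.1; 4.00: 5.0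
- theta (time / h: complex with two exchanged / %): 0.333: 0.2; 0.667: 1.0; 1.33: 1.2; 2.00: 1.9; 4.00: 3.4
- eta (time / h: complex with two exchanged / %): 0.833: 0.3; 1.50: 0.4; 2.50: 0.6; 3.00: 0.7; 4.00: 1.6

(each reading ± 0.3 percentage points)

- what is said of leaving ligand includes crystals
- crystals is a solid; its amount is given per volume of the solution
- candidate steps: 2 incoming ligand -> self-condensation product; starting complex + incoming ligand <-> leaving ligand + complex with one exchanged; starting complex <-> dormant form; complex with one exchanged + incoming ligand <-> leaving ligand + complex with two exchanged; crystals <-> leaving ligand
- "hardly changes" means that all values lie within two and a half points (for a concentration: within two and a half percent of the largest)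

* amount of complex with two exchanged at the end, in percent of the starting complex charged for north, north-east, east, south, in this order
* the shape of the row from first to last (falls, then rises / falls all the way / hardly changes / rises all the way / rises, then falls)

The scale needs a zero. Plain first order in starting complex makes y at a given time independent of the charge, and that case serves as the zero. The beta and eta runs at 4.00 h stand away from that zero. Their readings give 0.463: the charge penalty n, the drop in ln y per unit rise in ln charge.

But that pair is thin, since a scatter of 0.3 percentage points sits on a reading of 1.6%. The pair at 3.00 h reads 0.718, higher, so n is a range.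

A single power is also doubtful. Beta to theta reads 0.278, and theta to eta reads 0.701, steeper. Both stay positive, however, so the row should fall at each step.

Might the fall be too small to count? Scaling beta to the north charge at 4.00 h and applying n across the row gives a gap of 2.6 points, already beyond the band of "hardly changes". Run straight on to 6.0 h, this reckoning gives 6.36% for north and 2.43% for south, high if product growth bends.

The forecast differs from this reckoning: 6.8%, 5.5%, 3.8%, 1.9%, falls all the way, since “the rate levels off as complex is increased, and the percent yield drops”. Its ends imply n = 0.613, inside the range.

The flasks give 5.54%, 4.40%, 3.04%, 1.76%: falls all the way.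

    2 incoming ligand → self-condensation product (k = 8.46 × 10⁻⁴ M⁻¹ s⁻¹)
    starting complex + incoming ligand ⇌ leaving ligand + complex with one exchanged (K = 1.97, k = 0.00204 M⁻¹ s⁻¹)
    starting complex ⇌ dormant form (K = 10.0, k = 2.91 × 10⁻⁴ s⁻¹)
    complex with one exchanged + incoming ligand ⇌ leaving ligand + complex with two exchanged (K = 3.60, k = 2.95 × 10⁻⁴ M⁻¹ s⁻¹)
    crystals ⇌ leaving ligand, rate k5*(cs5 - [leaving ligand]) while solid is left; crystals form when [leaving ligand] > cs5 (solubility = 0.100 M, k = 0.00612 s⁻¹)

From north to south, a charge ratio of 8.00, the row has n = 0.551. Part of that penalty comes from the falling level of incoming ligand. With that level held, north reaches 17.9% and south 11.9%, so n shrinks to 0.197.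

The readings come from a simulation on assumed constants, noise included.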